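Chamigrene numbering is used: ring A is C1–C5 plus spiro C6 (C2–Br, C3(CH3)–Cl); ring B is C6–C11 (C7=CH2, C9–OH, C10–Br, C11 gem-dimethyl). Ring A is a masked Diels–Alder adduct: C6 and C5 are the α- and β-carbons of an exocyclic enone whose carbonyl is C7, and C1–C4 with the C3 methyl are isoprene. A catalytic asymmetric Diels–Alder reaction of isoprene with a dimedone-derived 6-methylene vinylogous ester therefore closes ring A and sets quaternary C6. Every other stereocentre is then relayed from C6: epoxidation, diaxial bromide opening and retentive chlorination on ring A, then bromination at C10 and reduction at C9.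

Key step: step 3

Remark: atom numbers in the text follow the chamigrene numbering above, while the systematic names of intermediates use their own spiro[5.5]undecane locants; it is assumed that either antipode of the step 3 catalyst can be chosen; the SMILES of the titanium–aluminium methylenating reagent in step 8 is drawn with σ-bonded cyclopentadienyl rings and without the Cl→Al dative bridge bond.

Step 1
Reactants: 1 dimedone (5,5-dimethylcyclohexane-1,3-dione)
Product: 2 3-ethoxy-5,5-dimethylcyclohex-2-en-1-one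
Conditions: EtOH, TsOH·H2O (cat.), toluene, reflux, Dean–Stark
Reagents that add atoms: ethanol, CCO
Why: Acid-catalysed enol etherification of the cyclic 1,3-diketone with azeotropic removal of water should give the vinylogous ester; no stereocentre is formed.

Step 2
Reactants: 2 3-ethoxy-5,5-dimethylcyclohex-2-en-1-one
Product: 5 3-ethoxy-5,5-dimethyl-6-methylidenecyclohex-2-en-1-one, via Mannich base 3 (not isolated), via ammonium iodide 4 (not isolated)
Conditions: LiN(iPr)2 (LDA), THF, −78 °C; Me2N=CH2+ I−, −78 → 0 °C; MeI, rt; NaHCO3 (aq), CH2Cl2, rt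
Reagents that add atoms: Eschenmoser's salt (N,N-dimethylmethyleneiminium iodide), C=[N+](C)C.[I-]; iodomethane (its carbon stays only in intermediate 4), CI
Why: Kinetic deprotonation of a vinylogous ester occurs at the α′ carbon (the future C6), and Mannich reaction with Eschenmoser's salt, quaternisation and E1cB loss of trimethylamine (Eschenmoser methylenation) should install the exocyclic methylene; no stereocentre remains.

Step 3
Reactants: 5 3-ethoxy-5,5-dimethyl-6-methylidenecyclohex-2-en-1-one; 6 isoprene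
Product: 7 (6S)-3-ethoxy-5,5,9-trimethylspiro[5.5]undeca-2,8-dien-1-one
Conditions: chiral imidodiphosphorimidate Brønsted acid HN[P(=NSO2CF3)(L)]2, L = 3,3′-bis[3,5-bis(trifluoromethyl)phenyl]-1,1′-binaphthalene-2,2′-diolate (5 mol %, antipode chosen to give 6S), isoprene (5 equiv), CHCl3, −40 °C
Reagents that add atoms: none
Why: The acid protonates the C7 carbonyl of 5 inside its chiral anion pocket, which lowers the LUMO of the s-cis exocyclic enone, and isoprene adds in a concerted, asynchronous [4+2] cycloaddition in which its more nucleophilic CH2 terminus (the one on the methyl-bearing carbon) bonds in advance to the unsubstituted β-carbon C5. The closest known reaction type is the chiral-Brønsted-acid-catalysed (and Lewis-acid-promoted) Diels–Alder reaction of exocyclic α-methylene ketones with 1,3-dienes that gives spiro[5.5]undecenones of the chamigrene class. Ring A is closed as a six-membered carbocycle by [4+2] cycloaddition, suprafacial on both partners, forming C5–C4 and C6–C1 in one operation. The only new stereocentre, quaternary C6, is controlled by the catalyst, whose counter-anion shields one face of the planar dienophile. The step needs para regioselectivity (C3 methyl 1,4 to C6), secured by matching of the largest HOMO and LUMO coefficients, and chemoselectivity for the exocyclic over the C8=C9 double bond, secured by the donor ethoxy group on C9 and the unhindered CH2 terminus.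

Step 4
Reactants: 7 (6S)-3-ethoxy-5,5,9-trimethylspiro[5.5]undeca-2,8-dien-1-one
Product: 8 (6S,8R,9S)-8,9-epoxy-3-ethoxy-5,5,9-trimethylspiro[5.5]undec-2-en-1-one (oxirane oxygen on the ring A face syn to C11, anti to C7)
Conditions: mCPBA, NaHCO3, CH2Cl2, 0 °C
Reagents that add atoms: 3-chloroperoxybenzoic acid, OOC(=O)c1cccc(Cl)c1
Why: Prilezhaev epoxidation should take the electron-rich trisubstituted C2=C3 bond (the push–pull C8=C9 bond is deactivated), and because the ring A half-chair keeps C11 (CMe2) equatorial and C7 axial, the peracid should add to the face anti to C7.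

Step 5
Reactants: 8 (6S,8R,9S)-8,9-epoxy-3-ethoxy-5,5,9-trimethylspiro[5.5]undec-2-en-1-one
Product: 9 (6S,8S,9S)-8-bromo-3-ethoxy-9-hydroxy-5,5,9-trimethylspiro[5.5]undec-2-en-1-one
Conditions: Li2NiBr4, THF, 0 °C → rt; pH 7 buffer
Reagents that add atoms: dilithium tetrabromonickelate, [Li+].[Li+].Br[Ni-2](Br)(Br)Br
Why: Nucleophilic bromide should open the epoxide in the trans-diaxial (Fürst–Plattner) sense at the secondary carbon C2 with inversion, as 5α,6α-epoxy steroids open at C6, which places Br axial on C2 on the C7 face and leaves the tertiary C3–OH axial on the C11 face.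

Step 6
Reactants: 9 (6S,8S,9S)-8-bromo-3-ethoxy-9-hydroxy-5,5,9-trimethylspiro[5.5]undec-2-en-1-one
Product: 11 (6S,8S,9S)-8-bromo-9-chloro-3-ethoxy-5,5,9-trimethylspiro[5.5]undec-2-en-1-one, via tertiary chlorosulfite 10 (not isolated)
Conditions: SOCl2, CH2Cl2, −40 → 0 °C (no base)
Reagents that add atoms: thionyl chloride, O=S(Cl)Cl
Why: The chlorosulfite should ionise with anchimeric assistance by the anti-periplanar C2–Br (bromonium ion on the C7 face), and chloride should reopen it at the tertiary carbon C3 from the side of the departed oxygen (Markovnikov and trans-diaxial), so that substitution occurs with overall retention by neighbouring-group participation and gives the anti C2–Br/C3–Cl pair.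

Step 7
Reactants: 11 (6S,8S,9S)-8-bromo-9-chloro-3-ethoxy-5,5,9-trimethylspiro[5.5]undec-2-en-1-one
Product: 13 (4R,6S,8S,9S)-4,8-dibromo-9-chloro-3-ethoxy-5,5,9-trimethylspiro[5.5]undec-2-en-1-one, via silyl dienol ether 12 (not isolated)
Conditions: tBuMe2SiOSO2CF3 (TBSOTf), Et3N, CH2Cl2, 0 °C; NBS, THF, −78 °C
Reagents that add atoms: N-bromosuccinimide, O=C1CCC(=O)N1Br; tert-butyldimethylsilyl triflate (its atoms stay only in intermediate 12), CC(C)(C)[Si](C)(C)OS(=O)(=O)C(F)(F)F
Why: Soft enolisation can only remove a γ-hydrogen at C10 (C6 is quaternary) and gives a 1-silyloxy-3-alkoxy diene that NBS should brominate at its terminal carbon C10 (vinylogous silyl enol ether bromination); the axial C2–Br of ring A pushes the C7–O bond toward C5, so C1 is pseudoaxial on ring B and NBS should enter anti to the pseudoaxial C11 methyl group, on the face of C1, giving Br at C10 cis to C1.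

Step 8
Reactants: 13 (4R,6S,8S,9S)-4,8-dibromo-9-chloro-3-ethoxy-5,5,9-trimethylspiro[5.5]undec-2-en-1-one
Product: 15 (2R,6R,8S,9S)-2,8-dibromo-9-chloro-1,1,9-trimethyl-5-methylidenespiro[5.5]undecan-3-one, via ethoxydiene 14 (not isolated)
Conditions: Cp2Ti(μ-Cl)(μ-CH2)AlMe2 (Tebbe reagent), pyridine (cat.), THF–toluene, −40 → 0 °C; oxalic acid (cat.), THF–H2O, 0 °C
Reagents that add atoms: Tebbe reagent Cp2Ti(μ-Cl)(μ-CH2)AlMe2, C[Al](C)C[Ti](Cl)(C1C=CC=C1)C1C=CC=C1; water, O
Why: Tebbe methylenation should convert the hindered, ester-like C7 carbonyl into the exocyclic methylene without base (alkyl halides are inert to it), and the resulting 2-ethoxy-1,3-diene should be hydrolysed under kinetic control by protonation at C8, as steroidal dienol ethers are, to the β,γ-unsaturated ketone without touching a stereocentre.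

Step 9
Reactants: 15 (2R,6R,8S,9S)-2,8-dibromo-9-chloro-1,1,9-trimethyl-5-methylidenespiro[5.5]undecan-3-one
Product: 16 (2R,3S,6R,8S,9S)-2,8-dibromo-9-chloro-1,1,9-trimethyl-5-methylidenespiro[5.5]undecan-3-ol (target)
Conditions: NaBH4, MeOH–CH2Cl2, −78 °C
Reagents that add atoms: none
Why: Small-hydride reduction of the α-bromo ketone under polar Felkin–Anh (Cornforth) control, with ring B held so that C10–Br is axial, should deliver hydride to C9 anti to the C–Br bond and give the cis-bromohydrin (C9–OH equatorial, cis to Br).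

Compound list
1 | dimedone (5,5-dimethylcyclohexane-1,3-dione) | CC1(C)CC(=O)CC(=O)C1 | starting material
2 | 3-ethoxy-5,5-dimethylcyclohex-2-en-1-one | CCOC1=CC(=O)CC(C)(C)C1 | intermediate
3 | rac-6-[(dimethylamino)methyl]-3-ethoxy-5,5-dimethylcyclohex-2-en-1-one (Mannich base) | CCOC1=CC(=O)C(CN(C)C)C(C)(C)C1 | intermediate (not isolated)
4 | rac-1-(4-ethoxy-6,6-dimethyl-2-oxocyclohex-3-en-1-yl)-N,N,N-trimethylmethanaminium iodide | CCOC1=CC(=O)C(C[N+](C)(C)C)C(C)(C)C1.[I-] | intermediate (not isolated)
5 | 3-ethoxy-5,5-dimethyl-6-methylidenecyclohex-2-en-1-one | CCOC1=CC(=O)C(=C)C(C)(C)C1 | intermediate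
6 | isoprene (2-methylbuta-1,3-diene) | C=CC(C)=C | starting material
7 | (6S)-3-ethoxy-5,5,9-trimethylspiro[5.5]undeca-2,8-dien-1-one | O=C1C=C(OCC)CC(C)(C)[C@@]12CCC(C)=CC2 | intermediate
8 | (6S,8R,9S)-8,9-epoxy-3-ethoxy-5,5,9-trimethylspiro[5.5]undec-2-en-1-one | O=C1C=C(OCC)CC(C)(C)[C@@]12CC[C@]3(C)O[C@@H]3C2 | intermediate
9 | (6S,8S,9S)-8-bromo-3-ethoxy-9-hydroxy-5,5,9-trimethylspiro[5.5]undec-2-en-1-one | O=C1C=C(OCC)CC(C)(C)[C@@]12CC[C@](C)(O)[C@@H](Br)C2 | intermediate
10 | (6S,8S,9S)-8-bromo-3-ethoxy-5,5,9-trimethyl-1-oxospiro[5.5]undec-2-en-9-yl chlorosulfite | O=C1C=C(OCC)CC(C)(C)[C@@]12CC[C@](C)(OS(=O)Cl)[C@@H](Br)C2 | intermediate (not isolated)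
11 | (6S,8S,9S)-8-bromo-9-chloro-3-ethoxy-5,5,9-trimethylspiro[5.5]undec-2-en-1-one | O=C1C=C(OCC)CC(C)(C)[C@@]12CC[C@](C)(Cl)[C@@H](Br)C2 | intermediate
12 | tert-butyl{[(6S,8S,9S)-8-bromo-9-chloro-3-ethoxy-5,5,9-trimethylspiro[5.5]undeca-1,3-dien-1-yl]oxy}dimethylsilane | CC(C)(C)[Si](C)(C)OC1=CC(OCC)=CC(C)(C)[C@@]12CC[C@](C)(Cl)[C@@H](Br)C2 | intermediate (not isolated)
13 | (4R,6S,8S,9S)-4,8-dibromo-9-chloro-3-ethoxy-5,5,9-trimethylspiro[5.5]undec-2-en-1-one | O=C1C=C(OCC)[C@H](Br)C(C)(C)[C@@]12CC[C@](C)(Cl)[C@@H](Br)C2 | intermediate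
14 | (4R,6R,8S,9S)-4,8-dibromo-9-chloro-3-ethoxy-5,5,9-trimethyl-1-methylidenespiro[5.5]undec-2-ene | C=C1C=C(OCC)[C@H](Br)C(C)(C)[C@@]12CC[C@](C)(Cl)[C@@H](Br)C2 | intermediate (not isolated)
15 | (2R,6R,8S,9S)-2,8-dibromo-9-chloro-1,1,9-trimethyl-5-methylidenespiro[5.5]undecan-3-one | C=C1CC(=O)[C@H](Br)C(C)(C)[C@@]12CC[C@](C)(Cl)[C@@H](Br)C2 | intermediate
16 | (2R,3S,6R,8S,9S)-2,8-dibromo-9-chloro-1,1,9-trimethyl-5-methylidenespiro[5.5]undecan-3-ol | C=C1C[C@H](O)[C@H](Br)C(C)(C)[C@@]12CC[C@](C)(Cl)[C@@H](Br)C2 | target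

Total step count: 9. Longest linear sequence: 9 steps (from dimedone).

Steps most likely to fail

Step 7. The bromination may take the other face of C10 (anti to the pseudoaxial ring A methylene C1 instead of anti to the pseudoaxial C11 methyl group), or occur partly at C8. The fallback sets out from 7 and returns at 13, and moves the C10 bromination ahead of the ring A chemistry. In 7 the C7 carbonyl leans toward the sp2 carbon C2, so ring B has the opposite twist (C5 pseudoaxial), and the same intrinsic facial preference would now place bromine cis to C1. Compound 7 would be converted with TBSOTf/Et3N into tert-butyl{[(6S)-3-ethoxy-5,5,9-trimethylspiro[5.5]undeca-1,3,8-trien-1-yl]oxy}dimethylsilane F3 and brominated with NBS to (4R,6S)-4-bromo-3-ethoxy-5,5,9-trimethylspiro[5.5]undeca-2,8-dien-1-one F4. mCPBA should then give (4R,6S,8R,9S)-4-bromo-8,9-epoxy-3-ethoxy-5,5,9-trimethylspiro[5.5]undec-2-en-1-one F5, and Li2NiBr4 should give (4R,6S,8S,9S)-4,8-dibromo-3-ethoxy-9-hydroxy-5,5,9-trimethylspiro[5.5]undec-2-en-1-one F6. SOCl2 should convert this, through (4R,6S,8S,9S)-4,8-dibromo-3-ethoxy-5,5,9-trimethyl-1-oxospiro[5.5]undec-2-en-9-yl chlorosulfite F7, into 13.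

Step 9. Hydride delivery may lose facial selectivity, because attack anti to the axial C10–Br is opposed by the syn-axial C11 methyl group; base-induced migration of the exocyclic double bond into conjugation is a side process. The fallback sets out from 15 and returns at 16, and replaces substrate control by reagent control. It is a Corey–Bakshi–Shibata reduction with BH3·SMe2 and (R)-1-methyl-3,3-diphenyl-tetrahydro-1H,3H-pyrrolo[1,2-c][1,3,2]oxazaborole, the antipode that the usual CBS model predicts for the (9S)-alcohol when C10 is the large and C8 the small flank. It makes no new compound (F0).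

Step 3. The cycloaddition may be slow or poorly enantioselective, because the donor-substituted (vinylogous ester) carbonyl is a weaker dienophile and binds the acid strongly (product inhibition). The fallback sets out from 5 (with 6) and returns at 7; it keeps the cycloaddition and obtains the enantiomer by resolution. Me2AlCl in CH2Cl2 at −20 °C should give rac-3-ethoxy-5,5,9-trimethylspiro[5.5]undeca-2,8-dien-1-one F1. Preparative supercritical-fluid chromatography on a chiral stationary phase should then separate (6S)-7 from (6R)-3-ethoxy-5,5,9-trimethylspiro[5.5]undeca-2,8-dien-1-one F2, which is discarded.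

Further compounds
F1 | step 3 | rac-3-ethoxy-5,5,9-trimethylspiro[5.5]undeca-2,8-dien-1-one | O=C1C=C(OCC)CC(C)(C)C12CCC(C)=CC2
F2 | step 3 | (6R)-3-ethoxy-5,5,9-trimethylspiro[5.5]undeca-2,8-dien-1-one | O=C1C=C(OCC)CC(C)(C)[C@]12CCC(C)=CC2
F3 | step 7 | tert-butyl{[(6S)-3-ethoxy-5,5,9-trimethylspiro[5.5]undeca-1,3,8-trien-1-yl]oxy}dimethylsilane | CC(C)(C)[Si](C)(C)OC1=CC(OCC)=CC(C)(C)[C@@]12CCC(C)=CC2
F4 | step 7 | (4R,6S)-4-bromo-3-ethoxy-5,5,9-trimethylspiro[5.5]undeca-2,8-dien-1-one | O=C1C=C(OCC)[C@H](Br)C(C)(C)[C@@]12CCC(C)=CC2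
F5 | step 7 | (4R,6S,8R,9S)-4-bromo-8,9-epoxy-3-ethoxy-5,5,9-trimethylspiro[5.5]undec-2-en-1-one | O=C1C=C(OCC)[C@H](Br)C(C)(C)[C@@]12CC[C@]3(C)O[C@@H]3C2
F6 | step 7 | (4R,6S,8S,9S)-4,8-dibromo-3-ethoxy-9-hydroxy-5,5,9-trimethylspiro[5.5]undec-2-en-1-one | O=C1C=C(OCC)[C@H](Br)C(C)(C)[C@@]12CC[C@](C)(O)[C@@H](Br)C2
F7 | step 7 | (4R,6S,8S,9S)-4,8-dibromo-3-ethoxy-5,5,9-trimethyl-1-oxospiro[5.5]undec-2-en-9-yl chlorosulfite | O=C1C=C(OCC)[C@H](Br)C(C)(C)[C@@]12CC[C@](C)(OS(=O)Cl)[C@@H](Br)C2
F0 | step 9 | none | none
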